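**Retrosynthetic overview**

1. Last C–C bond: the exocyclic CH2–C4 bond of the six-membered β-triketone (dearomatised acylphloroglucinol) ring. It is made by Knoevenagel condensation and hydride transfer between the only free ring CH of the core and a cyclopentanecarbaldehyde; desilylation ends the route.
2. Feature on which the strategy rests: in the cyclopentane, the C(OH)CH3 carbon carries a two-carbon arm (ring CH plus the bridging CH2) and a three-carbon arm ending at the isopropenyl-bearing CH. This is C3 of (R)-linalool with C2–C1 and C4–C5–C6(–C7(=C8)CH3), so the ring is closed by the C2–C6 bond.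
3. Key disconnection C2–C6: aldehyde α-carbon (as enamine) to the internal terminus of a 2-methylallyl–palladium unit, 5-exo. The precursor comes from linalool by silylation, E-methyl oxidation, carbonate formation, hydroboration–oxidation of the vinyl group and oxidation.
4. Core: ring closed by Dieckmann cyclisation of a triacylmethane ester. Its quaternary C(CH3)(prenyl) centre comes from a double Fráter–Seebach alkylation of ethyl (S)-3-hydroxybutanoate.
5. Ring order: cyclopentane (step 6), cyclohexanetrione in a second branch (step 12), union (step 13), deprotection (step 14).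

Key step: step 6

Assumption 1: the β-tri- and tetracarbonyl compounds 16–20 are drawn as one tautomer each; they are enolised and their tautomers interconvert.
Assumption 2: in step 6 the BINAP antipode that is matched with the C3 stereocentre is used; the sense of induction is to be established in a first trial.
Convention: metal enolates and catalyst-bound species are described in the Why lines and carry no number; covalent intermediates that are not isolated are numbered.

**Route**

Step 1
Reactants: 1 (R)-(−)-linalool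
Product: 2 triethyl{[(3R)-3,7-dimethylocta-1,6-dien-3-yl]oxy}silane
Conditions: TESOTf, 2,6-lutidine, CH2Cl2, −78 to 0 °C
Reagents that add atoms: triethylsilyl trifluoromethanesulfonate, CC[Si](CC)(CC)OS(=O)(=O)C(F)(F)F
Why: Silyl triflate/lutidine silylation caps the hindered tertiary allylic alcohol without touching its stereocentre, and the triethylsilyl ether should then survive the oxidation, hydroboration and palladium steps.

Step 2
Reactants: 2 triethyl{[(3R)-3,7-dimethylocta-1,6-dien-3-yl]oxy}silane
Product: 4 (2E,6R)-2,6-dimethyl-6-[(triethylsilyl)oxy]octa-2,7-dien-1-ol, via enal 3 (not isolated)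
Conditions: SeO2 (0.3 equiv), t-BuOOH (3 equiv), salicylic acid (0.1 equiv), CH2Cl2, rt; then NaBH4, MeOH, 0 °C
Reagents that add atoms: tert-butyl hydroperoxide, CC(C)(C)OO
Why: Catalytic SeO2/t-BuOOH allylic oxidation (ene reaction then [2,3]-sigmatropic shift) attacks the trisubstituted alkene at its E-methyl group, the vinyl group having no allylic hydrogen, and the borohydride treatment returns the over-oxidised enal 3 to the E-allylic alcohol.

Step 3
Reactants: 4 (2E,6R)-2,6-dimethyl-6-[(triethylsilyl)oxy]octa-2,7-dien-1-ol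
Product: 5 methyl (2E,6R)-2,6-dimethyl-6-[(triethylsilyl)oxy]octa-2,7-dien-1-yl carbonate
Conditions: ClCO2Me, pyridine, CH2Cl2, 0 °C
Reagents that add atoms: methyl chloroformate, COC(=O)Cl
Why: Acylation of the primary allylic alcohol with a chloroformate gives the carbonate, a leaving group that Pd(0) ionises irreversibly and that releases its own base.

Step 4
Reactants: 5 methyl (2E,6R)-2,6-dimethyl-6-[(triethylsilyl)oxy]octa-2,7-dien-1-yl carbonate
Product: 7 methyl (2E,6R)-8-hydroxy-2,6-dimethyl-6-[(triethylsilyl)oxy]oct-2-en-1-yl carbonate, via B-alkyl-9-BBN adduct 6 (not isolated)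
Conditions: 9-BBN, THF, 0 °C to rt; then NaBO3·4H2O, H2O, rt
Reagents that add atoms: 9-borabicyclo[3.3.1]nonane, B1C2CCCC1CCC2 (its atoms stay in 6 only); sodium perborate tetrahydrate, [Na+].[Na+].O[B-]1(O)OO[B-](O)(O)OO1 (hydroxyl oxygen of 7)
Why: Hydroboration–oxidation with 9-BBN is selective for the monosubstituted vinyl group over the trisubstituted alkene and places boron on the terminal carbon, and perborate should oxidise the C–B bond without cleaving the methyl carbonate.

Step 5
Reactants: 7 methyl (2E,6R)-8-hydroxy-2,6-dimethyl-6-[(triethylsilyl)oxy]oct-2-en-1-yl carbonate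
Product: 8 methyl (2E,6R)-2,6-dimethyl-8-oxo-6-[(triethylsilyl)oxy]oct-2-en-1-yl carbonate
Conditions: Dess–Martin periodinane, NaHCO3, CH2Cl2, 0 °C to rt
Reagents that add atoms: none
Why: Dess–Martin oxidation under bicarbonate buffer converts the primary alcohol into the aldehyde without touching the alkene, carbonate or silyl ether and without a base that could start β-elimination.

Step 6
Reactants: 8 methyl (2E,6R)-2,6-dimethyl-8-oxo-6-[(triethylsilyl)oxy]oct-2-en-1-yl carbonate
Product: 10 (1S,2R,5R)-2-methyl-5-(prop-1-en-2-yl)-2-[(triethylsilyl)oxy]cyclopentane-1-carbaldehyde, via pyrrolidine enamine 9 (not isolated)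
Conditions: Pd2(dba)3 (2.5 mol %), BINAP (6 mol %, in the antipode that leads to 10), pyrrolidine (0.5 equiv), THF, rt
Reagents that add atoms: none
Why: Pd(0) ionises the allylic carbonate (loss of CO2 and methoxide) to a 2-methyl-η3-allyl complex while pyrrolidine converts the aldehyde into enamine 9, whose α-carbon (C2, linalool numbering) attacks the internal allyl terminus C6 anti to palladium; hydrolysis of the iminium returns the amine. The closest known reaction type is the intramolecular Tsuji–Trost α-allylation of aldehydes under dual enamine/palladium catalysis, here applied to a 2-methylallyl unit. The cyclopentane closes in the 5-exo mode, which delivers the isopropenyl group directly, whereas attack on the CH2 terminus would be a 7-endo closure. The C6 stereocentre is set by the allyl face that is attacked: the diastereomeric allyl complexes interconvert by η3–η1–η3 slippage at the CH2 terminus, so the chiral bisphosphine, acting on top of the weak bias of the quaternary C3 (methyl versus silyloxy), should select the face that puts isopropenyl trans to the silyloxy group. The C2 stereocentre is under thermodynamic control, because the α-CH of the product iminium/enamine equilibrates to the isomer with formyl trans to both the isopropenyl group and the C3 methyl group. The step needs C- over N-allylation and no β-elimination: the intramolecular 5-exo carbon attack should outrun intermolecular attack by nitrogen, and the tertiary triethylsilyloxy group is a poor β-leaving group under acid-free conditions.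

Step 7
Reactants: 11 ethyl (S)-3-hydroxybutanoate
Product: 12 ethyl (2S,3S)-3-hydroxy-2-methylbutanoate
Conditions: LDA (2.2 equiv), THF, −78 to −20 °C; MeI, DMPU, −78 to 0 °C
Reagents that add atoms: iodomethane, CI
Why: Fráter–Seebach alkylation: the chelated lithium alkoxide–enolate dianion is methylated on the face away from the C3 methyl group, which sets C2 anti to the hydroxyl group.

Step 8
Reactants: 12 ethyl (2S,3S)-3-hydroxy-2-methylbutanoate
Product: 13 ethyl (2S,3S)-3-hydroxy-2-methyl-2-(3-methylbut-2-en-1-yl)butanoate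
Conditions: LDA (2.3 equiv), THF, −78 to −15 °C; prenyl bromide, DMPU, −78 to 0 °C
Reagents that add atoms: 1-bromo-3-methylbut-2-ene, CC(C)=CCBr
Why: A second Fráter–Seebach alkylation of the tetrasubstituted chelated enolate takes the prenyl group in from the same face as before, so the quaternary centre forms with prenyl anti and methyl syn to the hydroxyl group, and any minor diastereomer can be removed at this stage.

Step 9
Reactants: 13 ethyl (2S,3S)-3-hydroxy-2-methyl-2-(3-methylbut-2-en-1-yl)butanoate
Product: 14 ethyl (2S)-2-acetyl-2,5-dimethylhex-4-enoate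
Conditions: Dess–Martin periodinane, NaHCO3, CH2Cl2, rt
Reagents that add atoms: none
Why: Dess–Martin oxidation of the secondary alcohol gives the β-keto ester, whose quaternary carbon has no α-hydrogen and so cannot lose its configuration.

Step 10
Reactants: 14 ethyl (2S)-2-acetyl-2,5-dimethylhex-4-enoate
Product: 15 ethyl (2S)-2,6-dimethyl-2-(3-methylbut-2-en-1-yl)-3,5-dioxoheptanoate
Conditions: LiHMDS (2.2 equiv), THF, −78 °C; 1-isobutyrylbenzotriazole, −78 to 0 °C; aq. NH4Cl
Reagents that add atoms: 1-(2-methylpropanoyl)-1H-benzotriazole, CC(C)C(=O)n1nnc2ccccc12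
Why: Crossed Claisen-type C-acylation: the acetyl methyl is the only enolisable position, its lithium enolate is acylated at carbon by the N-acylbenzotriazole, and the second equivalent of base takes up the more acidic β-diketone as it forms.

Step 11
Reactants: 15 ethyl (2S)-2,6-dimethyl-2-(3-methylbut-2-en-1-yl)-3,5-dioxoheptanoate
Product: 16 ethyl (2S)-4-acetyl-2,6-dimethyl-2-(3-methylbut-2-en-1-yl)-3,5-dioxoheptanoate
Conditions: MgCl2, pyridine, AcCl, CH2Cl2, 0 °C to rt
Reagents that add atoms: acetyl chloride, CC(=O)Cl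
Why: Magnesium-chelate-mediated C-acylation of a β-diketone with an acid chloride puts the acetyl group on the central carbon and gives the enolised triacylmethane.

Step 12
Reactants: 16 ethyl (2S)-4-acetyl-2,6-dimethyl-2-(3-methylbut-2-en-1-yl)-3,5-dioxoheptanoate
Product: 17 (6R)-3,5-dihydroxy-6-methyl-2-(2-methylpropanoyl)-6-(3-methylbut-2-en-1-yl)cyclohexa-2,4-dien-1-one
Conditions: LDA (3.3 equiv), THF, −78 to 0 °C; then 1 M HCl
Reagents that add atoms: none
Why: Dieckmann-type (6-exo-trig) Claisen cyclisation: LDA forms the dianion by kinetic deprotonation of the acetyl methyl group, which attacks the ester as in the classical closure of δ-keto esters to cyclohexane-1,3-diones, and because the ester carbon ends next to the free ring CH and the ketone carbon next to the acyl-bearing carbon, the quaternary centre of 14 is carried over unchanged (its descriptor becomes R only through the change in CIP priorities).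

Step 13
Reactants: 10 (1S,2R,5R)-2-methyl-5-(prop-1-en-2-yl)-2-[(triethylsilyl)oxy]cyclopentane-1-carbaldehyde; 17 (6R)-3,5-dihydroxy-6-methyl-2-(2-methylpropanoyl)-6-(3-methylbut-2-en-1-yl)cyclohexa-2,4-dien-1-one
Product: 19 (6R)-3,5-dihydroxy-6-methyl-4-{[(1S,2R,5R)-2-methyl-5-(prop-1-en-2-yl)-2-[(triethylsilyl)oxy]cyclopentyl]methyl}-2-(2-methylpropanoyl)-6-(3-methylbut-2-en-1-yl)cyclohexa-2,4-dien-1-one, via alkylidene triketone 18 (not isolated)
Conditions: Hantzsch ester (1.2 equiv), L-proline (20 mol %), CH2Cl2, rt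
Reagents that add atoms: none
Why: Three-component reductive alkylation: proline-catalysed Knoevenagel condensation at the only free ring CH of 17 gives alkylidene 18, which is reduced in situ by conjugate hydride transfer from the Hantzsch ester, and the trans relation between the formyl-derived carbon and the isopropenyl group is the thermodynamic one and should keep the alkene from cyclising onto 18.

Step 14
Reactants: 19 (6R)-3,5-dihydroxy-6-methyl-4-{[(1S,2R,5R)-2-methyl-5-(prop-1-en-2-yl)-2-[(triethylsilyl)oxy]cyclopentyl]methyl}-2-(2-methylpropanoyl)-6-(3-methylbut-2-en-1-yl)cyclohexa-2,4-dien-1-one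
Product: 20 (6R)-3,5-dihydroxy-4-{[(1S,2R,5R)-2-hydroxy-2-methyl-5-(prop-1-en-2-yl)cyclopentyl]methyl}-6-methyl-2-(2-methylpropanoyl)-6-(3-methylbut-2-en-1-yl)cyclohexa-2,4-dien-1-one
Conditions: HF·pyridine, pyridine, THF, 0 °C to rt
Reagents that add atoms: none
Why: Buffered fluoride desilylation should cleave the tertiary triethylsilyl ether without acid strong enough to engage the prenyl and isopropenyl groups or to cyclise the free tertiary alcohol onto the enolised triketone.

**Compound list**

1 | (R)-(−)-linalool, (3R)-3,7-dimethylocta-1,6-dien-3-ol | CC(C)=CCC[C@@](C)(O)C=C | starting material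
2 | triethyl{[(3R)-3,7-dimethylocta-1,6-dien-3-yl]oxy}silane | CC(C)=CCC[C@@](C)(O[Si](CC)(CC)CC)C=C | intermediate
3 | (2E,6R)-2,6-dimethyl-6-[(triethylsilyl)oxy]octa-2,7-dienal (not isolated) | O=C/C(C)=C/CC[C@@](C)(O[Si](CC)(CC)CC)C=C | intermediate
4 | (2E,6R)-2,6-dimethyl-6-[(triethylsilyl)oxy]octa-2,7-dien-1-ol | OC/C(C)=C/CC[C@@](C)(O[Si](CC)(CC)CC)C=C | intermediate
5 | methyl (2E,6R)-2,6-dimethyl-6-[(triethylsilyl)oxy]octa-2,7-dien-1-yl carbonate | COC(=O)OC/C(C)=C/CC[C@@](C)(O[Si](CC)(CC)CC)C=C | intermediate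
6 | B-alkyl-9-BBN adduct of 5, boron on the former terminal vinyl carbon, carbinol configuration as in 5 (not isolated) | COC(=O)OC/C(C)=C/CC[C@@](C)(O[Si](CC)(CC)CC)CCB1C2CCCC1CCC2 | intermediate
7 | methyl (2E,6R)-8-hydroxy-2,6-dimethyl-6-[(triethylsilyl)oxy]oct-2-en-1-yl carbonate | COC(=O)OC/C(C)=C/CC[C@@](C)(O[Si](CC)(CC)CC)CCO | intermediate
8 | methyl (2E,6R)-2,6-dimethyl-8-oxo-6-[(triethylsilyl)oxy]oct-2-en-1-yl carbonate (key-step precursor) | COC(=O)OC/C(C)=C/CC[C@@](C)(O[Si](CC)(CC)CC)CC=O | intermediate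
9 | (E)-pyrrolidine enamine of 8, methyl (2E,6R,7E)-2,6-dimethyl-8-(pyrrolidin-1-yl)-6-[(triethylsilyl)oxy]octa-2,7-dien-1-yl carbonate (not isolated) | COC(=O)OC/C(C)=C/CC[C@@](C)(O[Si](CC)(CC)CC)/C=C/N1CCCC1 | intermediate
10 | (1S,2R,5R)-2-methyl-5-(prop-1-en-2-yl)-2-[(triethylsilyl)oxy]cyclopentane-1-carbaldehyde (key-step product; formyl cis to silyloxy, trans to isopropenyl) | C=C(C)[C@@H]1CC[C@@](C)(O[Si](CC)(CC)CC)[C@H]1C=O | intermediate
11 | ethyl (S)-3-hydroxybutanoate | C[C@H](O)CC(=O)OCC | starting material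
12 | ethyl (2S,3S)-3-hydroxy-2-methylbutanoate (anti) | C[C@H](O)[C@H](C)C(=O)OCC | intermediate
13 | ethyl (2S,3S)-3-hydroxy-2-methyl-2-(3-methylbut-2-en-1-yl)butanoate | C[C@H](O)[C@](C)(CC=C(C)C)C(=O)OCC | intermediate
14 | ethyl (2S)-2-acetyl-2,5-dimethylhex-4-enoate | CC(=O)[C@](C)(CC=C(C)C)C(=O)OCC | intermediate
15 | ethyl (2S)-2,6-dimethyl-2-(3-methylbut-2-en-1-yl)-3,5-dioxoheptanoate | CC(C)C(=O)CC(=O)[C@](C)(CC=C(C)C)C(=O)OCC | intermediate
16 | ethyl (2S)-4-acetyl-2,6-dimethyl-2-(3-methylbut-2-en-1-yl)-3,5-dioxoheptanoate (triketo form drawn; C4 is enolised) | CC(C)C(=O)C(C(C)=O)C(=O)[C@](C)(CC=C(C)C)C(=O)OCC | intermediate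
17 | (6R)-3,5-dihydroxy-6-methyl-2-(2-methylpropanoyl)-6-(3-methylbut-2-en-1-yl)cyclohexa-2,4-dien-1-one (core triketone) | CC(C)C(=O)C1=C(O)C=C(O)[C@@](C)(CC=C(C)C)C1=O | intermediate
18 | Knoevenagel adduct of 10 and 17: C4 of 17 joined to the former formyl carbon of 10 by an exocyclic C=C of undefined geometry (not isolated) | C=C(C)[C@@H]1CC[C@@](C)(O[Si](CC)(CC)CC)[C@H]1C=C1C(=O)[C@@](C)(CC=C(C)C)C(O)=C(C(=O)C(C)C)C1=O | intermediate
19 | (6R)-3,5-dihydroxy-6-methyl-4-{[(1S,2R,5R)-2-methyl-5-(prop-1-en-2-yl)-2-[(triethylsilyl)oxy]cyclopentyl]methyl}-2-(2-methylpropanoyl)-6-(3-methylbut-2-en-1-yl)cyclohexa-2,4-dien-1-one | C=C(C)[C@@H]1CC[C@@](C)(O[Si](CC)(CC)CC)[C@H]1CC1=C(O)[C@@](C)(CC=C(C)C)C(=O)C(C(=O)C(C)C)=C1O | intermediate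
20 | (6R)-3,5-dihydroxy-4-{[(1S,2R,5R)-2-hydroxy-2-methyl-5-(prop-1-en-2-yl)cyclopentyl]methyl}-6-methyl-2-(2-methylpropanoyl)-6-(3-methylbut-2-en-1-yl)cyclohexa-2,4-dien-1-one | C=C(C)[C@@H]1CC[C@@](C)(O)[C@H]1CC1=C(O)[C@@](C)(CC=C(C)C)C(=O)C(C(=O)C(C)C)=C1O | target

**Step count and risks**

Total step count: 14. Longest linear sequence: 8 steps (steps 1–6, 13, 14 from linalool; equally steps 7–12, 13, 14 from ethyl (S)-3-hydroxybutanoate).

Steps most likely to fail, in order: step 6, step 13, step 12.

Step 6. The allyl face may be attacked with poor selectivity if the ligand does not override the small bias of the quaternary C3, giving the epimer with isopropenyl cis to the silyloxy group. The enamine may also lose triethylsilanol by β-elimination, or the amine may be used up by N-allylation. The fallback sets the isopropenyl-bearing centre by reagent control and closes the ring by substitution with inversion; it sets out from 2 and comes back at 10. Shi epoxidation of the trisubstituted alkene of 2 with the D-fructose-derived ketone should give triethyl{[(3R)-5-[(2R)-3,3-dimethyloxiran-2-yl]-3-methylpent-1-en-3-yl]oxy}silane F1. Hydroboration–oxidation of the vinyl group (9-BBN, then perborate) gives the epoxy alcohol (3R)-5-[(2R)-3,3-dimethyloxiran-2-yl]-3-methyl-3-[(triethylsilyl)oxy]pentan-1-ol F2. Direct oxidation with TEMPO, PhI(OAc)2 and NH4OAc gives the epoxy nitrile (3R)-5-[(2R)-3,3-dimethyloxiran-2-yl]-3-methyl-3-[(triethylsilyl)oxy]pentanenitrile F3. Stork epoxynitrile cyclisation (LiHMDS, toluene/THF, −78 to 0 °C) opens the epoxide 5-exo-tet at its secondary carbon with inversion and gives (1R,2R,5R)-5-(2-hydroxypropan-2-yl)-2-methyl-2-[(triethylsilyl)oxy]cyclopentane-1-carbonitrile F4. Dehydration with Burgess reagent gives (1R,2R,5R)-2-methyl-5-(prop-1-en-2-yl)-2-[(triethylsilyl)oxy]cyclopentane-1-carbonitrile F5. DIBAL reduction and hydrolysis, with equilibration of the α-carbon, give aldehyde 10.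

Step 13. Condensation at the hindered formyl group may be slow, so that the aldehyde is diverted before the C–C bond forms. Once formed, the alkylidene may enolise towards the cyclopentane, eliminate silanol, or be trapped by the isopropenyl group before hydride transfer. The fallback forms the CH2–ring bond by olefination and closes the six-membered ring last; it sets out from 10, uses 15, and comes back at 19. Horner–Wadsworth–Emmons reaction of 10 with triethyl phosphonoacetate gives ethyl (2E)-3-[(1S,2R,5R)-2-methyl-5-(prop-1-en-2-yl)-2-[(triethylsilyl)oxy]cyclopentyl]prop-2-enoate F8. Conjugate reduction with Stryker's reagent gives ethyl 3-[(1S,2R,5R)-2-methyl-5-(prop-1-en-2-yl)-2-[(triethylsilyl)oxy]cyclopentyl]propanoate F9. Saponification with LiOH gives 3-[(1S,2R,5R)-2-methyl-5-(prop-1-en-2-yl)-2-[(triethylsilyl)oxy]cyclopentyl]propanoic acid F10. 1-Chloro-N,N,2-trimethylpropenylamine converts it under neutral conditions into 3-[(1S,2R,5R)-2-methyl-5-(prop-1-en-2-yl)-2-[(triethylsilyl)oxy]cyclopentyl]propanoyl chloride F11. Magnesium-mediated C-acylation of β-diketone 15 (MgCl2, pyridine) gives ethyl (2S)-2,6-dimethyl-2-(3-methylbut-2-en-1-yl)-4-{3-[(1S,2R,5R)-2-methyl-5-(prop-1-en-2-yl)-2-[(triethylsilyl)oxy]cyclopentyl]propanoyl}-3,5-dioxoheptanoate F12. Dieckmann closure of its dianion (LDA) through the side-chain α-methylene then gives 19.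

Step 12. The triacylmethane may be deacylated (retro-Claisen), or the second deprotonation may be incomplete or occur at the isobutyryl methine, so that the ring does not close. The fallback makes the ring-closing carbon a doubly activated methylene; it sets out from 15 and comes back at 17. C-Acylation of 15 with methyl malonyl chloride (MgCl2, pyridine) gives 1-ethyl 7-methyl (2S)-2-methyl-2-(3-methylbut-2-en-1-yl)-4-(2-methylpropanoyl)-3,5-dioxoheptanedioate F6. Dieckmann cyclisation under mild base (DBU or KOt-Bu) gives methyl (3R)-2,6-dihydroxy-3-methyl-3-(3-methylbut-2-en-1-yl)-5-(2-methylpropanoyl)-4-oxocyclohexa-1,5-diene-1-carboxylate F7. Krapcho dealkoxycarbonylation (LiCl, wet DMSO, heat) gives 17.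

**Further compounds**

F1 | step 6 | triethyl{[(3R)-5-[(2R)-3,3-dimethyloxiran-2-yl]-3-methylpent-1-en-3-yl]oxy}silane | CC1(C)O[C@@H]1CC[C@@](C)(O[Si](CC)(CC)CC)C=C
F2 | step 6 | (3R)-5-[(2R)-3,3-dimethyloxiran-2-yl]-3-methyl-3-[(triethylsilyl)oxy]pentan-1-ol | CC1(C)O[C@@H]1CC[C@@](C)(O[Si](CC)(CC)CC)CCO
F3 | step 6 | (3R)-5-[(2R)-3,3-dimethyloxiran-2-yl]-3-methyl-3-[(triethylsilyl)oxy]pentanenitrile | CC1(C)O[C@@H]1CC[C@@](C)(O[Si](CC)(CC)CC)CC#N
F4 | step 6 | (1R,2R,5R)-5-(2-hydroxypropan-2-yl)-2-methyl-2-[(triethylsilyl)oxy]cyclopentane-1-carbonitrile | CC(C)(O)[C@@H]1CC[C@@](C)(O[Si](CC)(CC)CC)[C@H]1C#N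
F5 | step 6 | (1R,2R,5R)-2-methyl-5-(prop-1-en-2-yl)-2-[(triethylsilyl)oxy]cyclopentane-1-carbonitrile | C=C(C)[C@@H]1CC[C@@](C)(O[Si](CC)(CC)CC)[C@H]1C#N
F6 | step 12 | 1-ethyl 7-methyl (2S)-2-methyl-2-(3-methylbut-2-en-1-yl)-4-(2-methylpropanoyl)-3,5-dioxoheptanedioate | CC(C)C(=O)C(C(=O)CC(=O)OC)C(=O)[C@](C)(CC=C(C)C)C(=O)OCC
F7 | step 12 | methyl (3R)-2,6-dihydroxy-3-methyl-3-(3-methylbut-2-en-1-yl)-5-(2-methylpropanoyl)-4-oxocyclohexa-1,5-diene-1-carboxylate | COC(=O)C1=C(O)[C@@](C)(CC=C(C)C)C(=O)C(C(=O)C(C)C)=C1O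
F8 | step 13 | ethyl (2E)-3-[(1S,2R,5R)-2-methyl-5-(prop-1-en-2-yl)-2-[(triethylsilyl)oxy]cyclopentyl]prop-2-enoate | C=C(C)[C@@H]1CC[C@@](C)(O[Si](CC)(CC)CC)[C@H]1/C=C/C(=O)OCC
F9 | step 13 | ethyl 3-[(1S,2R,5R)-2-methyl-5-(prop-1-en-2-yl)-2-[(triethylsilyl)oxy]cyclopentyl]propanoate | C=C(C)[C@@H]1CC[C@@](C)(O[Si](CC)(CC)CC)[C@H]1CCC(=O)OCC
F10 | step 13 | 3-[(1S,2R,5R)-2-methyl-5-(prop-1-en-2-yl)-2-[(triethylsilyl)oxy]cyclopentyl]propanoic acid | C=C(C)[C@@H]1CC[C@@](C)(O[Si](CC)(CC)CC)[C@H]1CCC(=O)O
F11 | step 13 | 3-[(1S,2R,5R)-2-methyl-5-(prop-1-en-2-yl)-2-[(triethylsilyl)oxy]cyclopentyl]propanoyl chloride | C=C(C)[C@@H]1CC[C@@](C)(O[Si](CC)(CC)CC)[C@H]1CCC(=O)Cl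
F12 | step 13 | ethyl (2S)-2,6-dimethyl-2-(3-methylbut-2-en-1-yl)-4-{3-[(1S,2R,5R)-2-methyl-5-(prop-1-en-2-yl)-2-[(triethylsilyl)oxy]cyclopentyl]propanoyl}-3,5-dioxoheptanoate | C=C(C)[C@@H]1CC[C@@](C)(O[Si](CC)(CC)CC)[C@H]1CCC(=O)C(C(=O)C(C)C)C(=O)[C@](C)(CC=C(C)C)C(=O)OCC
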